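I start from what is left at the moment in question: with 50 % converted, c(substrate) in the flask is 15.0 mM, the charge of theta, but alpha, the furthest of the earlier runs, still holds 56.0 % substrate at its last reading, so that moment lies past the readings and what I tell of its rate is an extrapolation.

the same everywhere: reagent 1.05 equiv
- gamma: substrate 30 mM; free catalyst 2.8 mol%; run made earlier
- alpha: substrate 30 mM; free catalyst 4.4 mol%; run made earlier
- theta: substrate 15 mM; free catalyst 2 mol%; run made earlier
- flask: substrate 30 mM; free catalyst 2 mol%

| run | time / h | product / % | substrate / % |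
|---|---|---|---|
| gamma | 1.50 | 2.1 | 96.9 |
| gamma | 5.00 | 4.1 | 90.7 |
| gamma | 8.00 | 9.2 | 87.5 |
| gamma | 15.0 | 17.4 | 78.2 |
| gamma | 20.0 | 22.4 | 76.1 |
| gamma | 25.0 | 27.3 | 71.3 |
| alpha | 2.00 | 3.4 | 92.0 |
| alpha | 3.00 | 5.4 | 92.0 |
| alpha | 6.00 | 9.7 | 85.8 |
| alpha | 10.0 | 18.7 | 80.5 |
| alpha | 15.0 | 27.1 | 70.0 |
| alpha | 25.0 | 39.5 | 56.0 |
| theta | 2.00 | 0.5 | 97.8 |
| theta | 6.00 | 1.3 | 96.5 |
| theta | 12.0 | 4.7 | 94.0 |
| theta | 20.0 | 9.1 | 89.0 |
| theta | 25.0 | 9.8 | 88.4 |

(each reading ± 1 percentage point)

* apparent order in free catalyst when 50 % of the substrate are converted (percent change of the rate of making product for one percent more free catalyst charged)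

- what may be going on: substrate + free catalyst <-> catalyst intermediate A; reagent + catalyst intermediate A <-> catalyst intermediate B; catalyst intermediate B <-> catalyst intermediate C; catalyst intermediate C -> free catalyst + product; free catalyst <-> dormant form

Alpha holds 27.1 % product at 15.0 h and gamma 27.3 % at 25.0 h, so I have one conversion at two loadings. The logarithm of the ratio of those times over the logarithm of the ratio of the loadings is my same-conversion order, the power by which the time to a given conversion shrinks with catalyst charged: 1.13, a reading with its scatter. Alpha's time shrank by more than its loading grew, so I commit to an order above first.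

For the rate, gamma's early mean is 0.328 mM h⁻¹, and this power scales it to 0.224 mM h⁻¹ for the flask. Theta, at the same loading with half the charge, averages 0.0588 mM h⁻¹, a fall by 3.81. The thinner catalyst takes a factor 2.19 of that, and lower c(substrate) and c(reagent) take the remaining 1.74. So, reckoning as if the catalyst stood as it does in the hours those runs cover, I expect the flask near 0.129 mM h⁻¹ at the point asked about.

The forecast says 0.97, within 0.85 to 1.1, holding that bound catalyst “pulls the order just below 1”; my reading is higher.

The flask gives 1.2, at a rate of 0.116 mM h⁻¹ after 78.6 h.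

    substrate + free catalyst ⇌ catalyst intermediate A (K = 93.0 L mol⁻¹, k = 0.335 L mol⁻¹ s⁻¹)
    reagent + catalyst intermediate A ⇌ catalyst intermediate B (K = 25.0 L mol⁻¹, k = 0.0692 L mol⁻¹ s⁻¹)
    catalyst intermediate B ⇌ catalyst intermediate C (K = 1.80, k = 0.00150 s⁻¹)
    catalyst intermediate C → free catalyst + product (k = 4.98 × 10⁻⁴ s⁻¹)
    free catalyst ⇌ dormant form (K = 2.50, k = 1.01 × 10⁻⁵ s⁻¹)

The excess over first order is 0.237 in the flask, against 0.130 in my reading. A simulated run of this flask with the return of catalyst intermediate B to reagent and catalyst intermediate A taken away shows that this return holds the rate at that conversion back, by a factor of 3.10. The same return is a part of the excess, not the whole of it: without it the order at the same conversion is 1.1, lower by 0.150.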